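**Retrosynthetic overview**
1. Target 16 ⇐ hexabenzyl ether 15 ⇐ interflavan C4–C6 bond: C4 acetal 10 of the 2,3-cis upper unit plus the 2,3-trans lower unit 14; attack anti to the 3-OH gives 3,4-trans.
2. 10 ⇐ cis alcohol 9 ⇐ flavan-3-one 8; the ketone is what lets a bulky hydride set the 2,3-cis pair.
3. Key disconnection: C4–C4a of ring C in 8. Alkyne 6 is oxidised to an α-oxo gold carbene (a ketone α-carbon made electrophilic), which the electron-rich ring A carbon attacks; C2 comes from 6.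
4. Lower unit 14 ⇐ chromene 12 (hydroboration, trans) ⇐ mirror-image ether 11 (redox-neutral gold hydroarylation).
5. 6 and 11 ⇐ one racemic acetate 4 plus phenol 5 with mirror-image copper catalysts. Ring order: ring C (upper) and ring F (lower) are closed separately, then the halves are joined.

An enolonium-type coupling at the interflavan bond itself was not used: it passes through a 4-aryl-flavan-3-one, whose reduction is not expected to give the 2,3-cis-3,4-trans arrangement.

Assumption: the sense of induction of the copper–pybox catalyst is checked on a trial scale; the ligand antipode that gives R-6 is used in step 2 and its mirror image in step 6 (written below as (S,S) and (R,R)).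

**Step 1**
Reactants: 1 3,4-bis(benzyloxy)benzaldehyde; 2 ethynylmagnesium bromide
Product: 4 racemic 1-[3,4-bis(benzyloxy)phenyl]prop-2-yn-1-yl acetate, via bromomagnesium propargylic alkoxide 3 (not isolated)
Conditions: 2 (1.3 equiv), THF, 0 °C; then Ac2O (2 equiv), 0 °C to rt
Reagents that add atoms: acetic anhydride, CC(=O)OC(C)=O
Why: Grignard addition to the aldehyde and O-acylation of the alkoxide in the same flask; the product is racemic on purpose because the next step is enantioconvergent.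

**Step 2**
Reactants: 4 racemic propargylic acetate; 5 3-(benzyloxy)phenol
Product: 6 1-(benzyloxy)-3-{[(1R)-1-[3,4-bis(benzyloxy)phenyl]prop-2-yn-1-yl]oxy}benzene
Conditions: (CuOTf)2·C6H6 (5 mol %), (S,S)-Ph-pybox (10 mol %), i-Pr2NEt (1.2 equiv), CH2Cl2, −20 °C
Reagents that add atoms: none
Why: Copper-catalysed asymmetric propargylic substitution (Nishibayashi type): both enantiomers of 4 ionise at copper to one common planar species and the pybox ligand directs O-attack of the phenol to one face, setting the R centre that becomes C2 (S) of the upper unit.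

**Step 3 (key step)**
Reactants: 6 (R)-aryl propargyl ether
Product: 8 (2S)-7-(benzyloxy)-2-[3,4-bis(benzyloxy)phenyl]chroman-3-one, via α-oxo gold carbene 7 (not isolated)
Conditions: Me4tBuXPhosAuNTf2 (5 mol %), 2,6-dichloropyridine N-oxide (1.5 equiv), ClCH2CH2Cl, rt; used at once in step 4
Reagents that add atoms: 2,6-dichloropyridine N-oxide, [O-][n+]1c(Cl)cccc1Cl
Why: Gold-catalysed alkyne oxidation with intramolecular arene trapping (Zhang chroman-3-one synthesis): the N-oxide puts oxygen on the internal alkyne carbon, the carbene carbon next to the new C=O is electrophilic and is attacked by the ring A carbon para to the benzyloxy group, so two normally nucleophilic carbons are joined as C4–C4a and ring C closes without touching C2.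

**Step 4**
Reactants: 8 (2S)-flavan-3-one
Product: 9 (2S,3S)-7-(benzyloxy)-2-[3,4-bis(benzyloxy)phenyl]chroman-3-ol (2,3-cis)
Conditions: LiBH(s-Bu)3 (1.5 equiv), LiBr (3 equiv), THF, −78 °C; H2O
Reagents that add atoms: none
Why: Diastereoselective ketone reduction with a bulky hydride, which attacks the face opposite the C2 aryl group and gives the 2,3-cis alcohol (3S), as in the established 3-oxoflavan to epi-series reduction.

**Step 5**
Reactants: 9 (2S,3S)-alcohol
Product: 10 (2S,3S,4R)-7-(benzyloxy)-2-[3,4-bis(benzyloxy)phenyl]-4-(2-ethoxyethoxy)chroman-3-ol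
Conditions: DDQ (2 equiv), EtOCH2CH2OH (5 equiv), CH2Cl2, rt
Reagents that add atoms: 2-ethoxyethanol, CCOCCO
Why: DDQ benzylic oxidation (hydride abstraction at C4, helped by O1 and the para 7-benzyloxy group) with capture by the alcohol trans to the 3-OH; the C4 configuration of 10 does not matter because it is ionised again in step 9.

**Step 6**
Reactants: 4 racemic propargylic acetate; 5 3-(benzyloxy)phenol
Product: 11 1-(benzyloxy)-3-{[(1S)-1-[3,4-bis(benzyloxy)phenyl]prop-2-yn-1-yl]oxy}benzene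
Conditions: (CuOTf)2·C6H6 (5 mol %), (R,R)-Ph-pybox (10 mol %), i-Pr2NEt (1.2 equiv), CH2Cl2, −20 °C
Reagents that add atoms: none
Why: The same copper-catalysed asymmetric propargylic substitution with the mirror-image ligand sets the S centre that becomes C2 (R) of the lower unit.

**Step 7**
Reactants: 11 (S)-aryl propargyl ether
Product: 12 (2S)-7-(benzyloxy)-2-[3,4-bis(benzyloxy)phenyl]-2H-chromene
Conditions: Ph3PAuNTf2 (3 mol %), CH2Cl2, rt
Reagents that add atoms: none
Why: Gold-catalysed 6-endo-dig intramolecular hydroarylation of an aryl propargyl ether, closing para to the benzyloxy group and leaving the stereocentre untouched.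

**Step 8**
Reactants: 12 (2S)-2H-chromene
Product: 14 (2R,3S)-7-(benzyloxy)-2-[3,4-bis(benzyloxy)phenyl]chroman-3-ol (2,3-trans), via 3-borylflavan 13 (not isolated)
Conditions: BH3·THF (2 equiv), THF, 0 °C; then aq NaOH, H2O2, 0 °C to rt
Reagents that add atoms: borane–THF, [BH3-][O+]1CCCC1; hydrogen peroxide, OO
Why: Hydroboration–oxidation: boron adds to C3 (the styrene β-carbon) from the face opposite the C2 aryl group and is replaced by OH with retention, giving the 2,3-trans alcohol (3S).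

**Step 9**
Reactants: 10 C4 acetal of the upper unit; 14 (2R,3S)-alcohol
Product: 15 (2S,3S,4S)-7-(benzyloxy)-2-[3,4-bis(benzyloxy)phenyl]-4-{(2R,3S)-7-(benzyloxy)-2-[3,4-bis(benzyloxy)phenyl]-3-hydroxychroman-6-yl}chroman-3-ol (same arrangement in space as 16; the C4 descriptor reads S only because the benzyl groups change the priority order)
Conditions: 14 (4 equiv, excess recovered), TMSOTf (0.3 equiv), CH2Cl2, −40 to −20 °C; Et3N
Reagents that add atoms: none
Why: Lewis-acid-promoted Friedel–Crafts flavan coupling: ionisation at C4 of 10 and attack by C6 of 14 (para to O1, less hindered than C8) anti to the 3-OH gives the 3,4-trans (4→6) bond, while excess 14 suppresses oligomers.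

**Step 10**
Reactants: 15 hexabenzyl ether
Product: 16 (2S,3S,4R)-2-(3,4-dihydroxyphenyl)-4-[(2R,3S)-2-(3,4-dihydroxyphenyl)-3,7-dihydroxychroman-6-yl]chroman-3,7-diol (target)
Conditions: H2 (1 atm), Pd(OH)2/C, THF/MeOH/H2O, rt
Reagents that add atoms: none
Why: Hydrogenolysis of the six aryl benzyl ethers; no stereocentre is affected.

**Compound list**
1 | 3,4-bis(benzyloxy)benzaldehyde | O=Cc1ccc(OCc2ccccc2)c(OCc2ccccc2)c1 | starting material
2 | ethynylmagnesium bromide | C#C[Mg]Br | starting material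
3 | bromomagnesium 1-[3,4-bis(benzyloxy)phenyl]prop-2-yn-1-olate (racemic) | C#CC(O[Mg]Br)c1ccc(OCc2ccccc2)c(OCc2ccccc2)c1 | intermediate
4 | racemic 1-[3,4-bis(benzyloxy)phenyl]prop-2-yn-1-yl acetate | C#CC(OC(C)=O)c1ccc(OCc2ccccc2)c(OCc2ccccc2)c1 | intermediate
5 | 3-(benzyloxy)phenol | Oc1cccc(OCc2ccccc2)c1 | starting material
6 | 1-(benzyloxy)-3-{[(1R)-1-[3,4-bis(benzyloxy)phenyl]prop-2-yn-1-yl]oxy}benzene | C#C[C@@H](Oc1cccc(OCc2ccccc2)c1)c1ccc(OCc2ccccc2)c(OCc2ccccc2)c1 | intermediate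
7 | α-oxo gold carbene: Me4tBuXPhos-gold 3-[3-(benzyloxy)phenoxy]-3-[3,4-bis(benzyloxy)phenyl]-2-oxopropylidene cation, NTf2 salt (S by CIP; same arrangement in space as in 6) | CC(C)c1cc(C(C)C)c(-c2c(C)c(C)c(C)c(C)c2[P+](C(C)(C)C)(C(C)(C)C)[Au]=CC(=O)[C@@H](Oc2cccc(OCc3ccccc3)c2)c2ccc(OCc3ccccc3)c(OCc3ccccc3)c2)c(C(C)C)c1.[N-](S(=O)(=O)C(F)(F)F)S(=O)(=O)C(F)(F)F | intermediate
8 | (2S)-7-(benzyloxy)-2-[3,4-bis(benzyloxy)phenyl]chroman-3-one | c1ccccc1COc1ccc2c(c1)O[C@@H](c1ccc(OCc3ccccc3)c(OCc3ccccc3)c1)C(=O)C2 | intermediate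
9 | (2S,3S)-7-(benzyloxy)-2-[3,4-bis(benzyloxy)phenyl]chroman-3-ol | c1ccccc1COc1ccc2c(c1)O[C@@H](c1ccc(OCc3ccccc3)c(OCc3ccccc3)c1)[C@@H](O)C2 | intermediate
10 | (2S,3S,4R)-7-(benzyloxy)-2-[3,4-bis(benzyloxy)phenyl]-4-(2-ethoxyethoxy)chroman-3-ol | c1ccccc1COc1ccc2c(c1)O[C@@H](c1ccc(OCc3ccccc3)c(OCc3ccccc3)c1)[C@@H](O)[C@@H]2OCCOCC | intermediate
11 | 1-(benzyloxy)-3-{[(1S)-1-[3,4-bis(benzyloxy)phenyl]prop-2-yn-1-yl]oxy}benzene | C#C[C@H](Oc1cccc(OCc2ccccc2)c1)c1ccc(OCc2ccccc2)c(OCc2ccccc2)c1 | intermediate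
12 | (2S)-7-(benzyloxy)-2-[3,4-bis(benzyloxy)phenyl]-2H-chromene | c1ccccc1COc1ccc2c(c1)O[C@H](c1ccc(OCc3ccccc3)c(OCc3ccccc3)c1)C=C2 | intermediate
13 | [(2S,3S)-7-(benzyloxy)-2-[3,4-bis(benzyloxy)phenyl]chroman-3-yl]borane (boron trans to the aryl group) | c1ccccc1COc1ccc2c(c1)O[C@H](c1ccc(OCc3ccccc3)c(OCc3ccccc3)c1)[C@@H](B)C2 | intermediate
14 | (2R,3S)-7-(benzyloxy)-2-[3,4-bis(benzyloxy)phenyl]chroman-3-ol | c1ccccc1COc1ccc2c(c1)O[C@H](c1ccc(OCc3ccccc3)c(OCc3ccccc3)c1)[C@@H](O)C2 | intermediate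
15 | (2S,3S,4S)-7-(benzyloxy)-2-[3,4-bis(benzyloxy)phenyl]-4-{(2R,3S)-7-(benzyloxy)-2-[3,4-bis(benzyloxy)phenyl]-3-hydroxychroman-6-yl}chroman-3-ol | c1ccccc1COc1ccc2c(c1)O[C@@H](c1ccc(OCc3ccccc3)c(OCc3ccccc3)c1)[C@@H](O)[C@@H]2c1cc2c(cc1OCc1ccccc1)O[C@H](c1ccc(OCc3ccccc3)c(OCc3ccccc3)c1)[C@@H](O)C2 | intermediate
16 | (2S,3S,4R)-2-(3,4-dihydroxyphenyl)-4-[(2R,3S)-2-(3,4-dihydroxyphenyl)-3,7-dihydroxychroman-6-yl]chroman-3,7-diol | Oc1ccc2c(c1)O[C@@H](c1ccc(O)c(O)c1)[C@@H](O)[C@@H]2c1cc2c(cc1O)O[C@H](c1ccc(O)c(O)c1)[C@@H](O)C2 | target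

**Totals**
Total steps: 10. Longest linear sequence: 7 (steps 1, 2, 3, 4, 5, 9, 10).

**Steps most likely to fail, with fallbacks**

Step 3. The carbene could instead be attacked by ring B (giving an indan-2-one), the doubly activated benzylic ether could ionise at gold, or the ketone could epimerise at C2. The fallback sets out from 6 and comes back at 8. Treating 6 with Ph3PAuNTf2 without oxidant gives (2R)-7-(benzyloxy)-2-[3,4-bis(benzyloxy)phenyl]-2H-chromene F1. Hydroboration–oxidation (BH3·THF; NaOH, H2O2) gives the trans alcohol (2S,3R)-7-(benzyloxy)-2-[3,4-bis(benzyloxy)phenyl]chroman-3-ol F2. Dess–Martin periodinane in CH2Cl2 then gives ketone 8.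

Step 2 (and its twin, step 6). The electron-rich phenol may react through carbon, or the acetate may ionise without copper and erode the ee. The fallback sets out from 1 and comes back at 6 and 11. Addition of 2 to 1 with aqueous work-up gives racemic 1-[3,4-bis(benzyloxy)phenyl]prop-2-yn-1-ol F3. Lipase resolution (Novozym 435, vinyl acetate, toluene) leaves (S)-1-[3,4-bis(benzyloxy)phenyl]prop-2-yn-1-ol F4 and gives (R)-1-[3,4-bis(benzyloxy)phenyl]prop-2-yn-1-yl acetate F5 (configurations by the empirical lipase rule, to be checked). Mitsunobu etherification of F4 with 5 (PPh3, DIAD, toluene, 0 °C) inverts the centre and gives 6. Methanolysis of F5 (K2CO3, MeOH) gives (R)-1-[3,4-bis(benzyloxy)phenyl]prop-2-yn-1-ol F6, which under the same Mitsunobu conditions gives 11.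

Step 5. Ring A has no 5-oxygen, so hydride abstraction by DDQ may be slow or unselective. The fallback sets out from 9 and comes back at 15. Benzylic acetoxylation with Pb(OAc)4 in benzene gives (2S,3R,4R)-7-(benzyloxy)-2-[3,4-bis(benzyloxy)phenyl]-3-hydroxychroman-4-yl acetate F7 (2,3-cis, 3,4-trans). F7 is ionised with BF3·OEt2 in CH2Cl2 in the presence of excess 14 to give 15.

**Further compounds**
F1 | step 3 | (2R)-7-(benzyloxy)-2-[3,4-bis(benzyloxy)phenyl]-2H-chromene | c1ccccc1COc1ccc2c(c1)O[C@@H](c1ccc(OCc3ccccc3)c(OCc3ccccc3)c1)C=C2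
F2 | step 3 | (2S,3R)-7-(benzyloxy)-2-[3,4-bis(benzyloxy)phenyl]chroman-3-ol | c1ccccc1COc1ccc2c(c1)O[C@@H](c1ccc(OCc3ccccc3)c(OCc3ccccc3)c1)[C@H](O)C2
F3 | step 2 | racemic 1-[3,4-bis(benzyloxy)phenyl]prop-2-yn-1-ol | C#CC(O)c1ccc(OCc2ccccc2)c(OCc2ccccc2)c1
F4 | step 2 | (S)-1-[3,4-bis(benzyloxy)phenyl]prop-2-yn-1-ol | C#C[C@H](O)c1ccc(OCc2ccccc2)c(OCc2ccccc2)c1
F5 | step 2 | (R)-1-[3,4-bis(benzyloxy)phenyl]prop-2-yn-1-yl acetate | C#C[C@@H](OC(C)=O)c1ccc(OCc2ccccc2)c(OCc2ccccc2)c1
F6 | step 2 | (R)-1-[3,4-bis(benzyloxy)phenyl]prop-2-yn-1-ol | C#C[C@@H](O)c1ccc(OCc2ccccc2)c(OCc2ccccc2)c1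
F7 | step 5 | (2S,3R,4R)-7-(benzyloxy)-2-[3,4-bis(benzyloxy)phenyl]-3-hydroxychroman-4-yl acetate | c1ccccc1COc1ccc2c(c1)O[C@@H](c1ccc(OCc3ccccc3)c(OCc3ccccc3)c1)[C@@H](O)[C@@H]2OC(C)=O
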